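The next charge has to go somewhere, and the easy step is the clock. The summer run has 3 % of its substrate left at 2.50 h. Thursday's, the coldest new flask, is hotter than the summer run and gets the same 2.5 h. So I leave the time alone and count each flask's substrate as consumed at the end. In the winter run target reads 85 % at 40.0 min and 88 % at 50.0 min, with no fall beyond the scatter, so I allow for no loss of target. The choice of flask now hangs on how the consumed substrate divides.

all flasks: gas 0.61 mM (held)
- summer: substrate 0.018 M; temperature 45 °C; run made earlier
- winter: substrate 0.029 M; temperature 72 °C; run made earlier
- Thursday's: substrate 0.013 M; temperature 50 °C; time 2.5 h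
- Wednesday's: substrate 0.013 M; temperature 65 °C; time 2.5 h
- Sunday's: substrate 0.013 M; temperature 95 °C; time 2.5 h
- Tuesday's: substrate 0.013 M; temperature 80 °C; time 2.5 h

summer run (percent of the substrate charged)

| time / h | target / % | substrate / % |
|---|---|---|
| 0.133 | 10 | 77 |
| 0.417 | 22 | 43 |
| 0.667 | 29 | 25 |
| 1.00 | 35 | 14 |
| 1.50 | 39 | 4 |
| 2.00 | 40 | 4 |
| 2.50 | 41 | 3 |

winter run (percent of the substrate charged)

| time / min | target / % | substrate / % |
|---|---|---|
| 6.00 | 59 | 23 |
| 15.0 | 79 | 6 |
| 20.0 | 83 | 1 |
| 25.0 | 84 | 0 |
| 40.0 | 85 | 0 |
| 50.0 | 88 | 1 |

(readings scatter by 1.5 percentage points)

- what was read earlier has a scatter of 1.5 percentage points, one standard deviation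
- at the start none of the gas is in solution
- a reading or a percentage of target counts all its forms, free or not
- a reading of substrate is of its free form alone

1. the best flask by amount of target, in percent of the substrate charged; "all alike" if 1.5 percentage points covers them all (Thursday's / Wednesday's / Sunday's / Tuesday's / all alike)
2. amount of target at the end, in percent of the substrate charged, Thursday's
3. amount of target at the end, in percent of the substrate charged, Wednesday's
4. amount of target at the end, in percent of the substrate charged, Sunday's
5. amount of target at the end, in percent of the substrate charged, Tuesday's

I call s, a selectivity factor, the target formed divided by the substrate consumed that did not become target. Within the summer run, target per substrate consumed reads 0.435 at 0.133 h and 0.423 at 2.50 h, although the substrate has fallen far between them. The two runs differ in charge as well as in temperature, so leaving the smaller charge out of my reckoning is an assumption that these readings do not test. That leaves temperature, and I solve the two ends first. The last summer reading gives s = 0.732, and the winter reading at 40.0 min gives s = 5.67.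

To join them I draw a straight line of ln s against the reciprocal of the absolute temperature. Its slope, multiplied by the gas constant R, is ΔE, an apparent energy gap, a working slope through two runs of different charge and not the gap of any one step, which reads 69.2 kJ/mol. Along that line s is 1.10 for Thursday's, 3.44 for Wednesday's, 9.78 for Tuesday's and 25.6 for Sunday's. The target share is s/(1+s), which gives 52.3 %, 77.5 %, 90.7 % and 96.2 %. Sunday's beats Tuesday's by more than the margin of 1.5 percentage points, so my charge goes to Sunday's.

The forecast also names Sunday's, with 52 % for Thursday's, 77 % for Wednesday's, 90 % for Tuesday's and 94 % for Sunday's, which is below my figure because of its caution at the hot end: “so I shade that figure down”.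

Sunday's comes out best, with 48.8 % target for Thursday's, 75.6 % for Wednesday's and 90.9 % for Tuesday's, and these are the equations that ran:

    substrate → target (k = 0.0230 /min, Ea = 92.0 kJ/mol)
    substrate + reagent → intermediate A (k = 71.0 /M/min, Ea = 36.0 kJ/mol)
    reagent + intermediate A → side product (k = 330 /M/min, Ea = 63.0 kJ/mol)
    reagent + intermediate A → intermediate B (k = 230 /M/min, Ea = 54.0 kJ/mol)
    intermediate B ⇌ intermediate C (K = 0.420, k = 0.0140 /min, Ea = 91.0 kJ/mol, ΔH = −21.0 kJ/mol)
    substrate + target ⇌ idle adduct, settled at all times (K = 110 /M, ΔH = −31.0 kJ/mol)
    gas ⇌ reagent, rate k7*(csat - [reagent]) (kL = 0.870 /min)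
    (constants at 50 °C)

Sunday's gives 97.1 % target, 0.90 points from my reckoning, beside 1.98 % side product at 2.50 h. Its s is 33.5, against 25.6 on my line. Taken down with ΔE to a flask like Thursday's kept at 35 °C, the line gives s = 0.313. With the free substrate and the substrate bound in idle adduct taken off, 92.3 % of the charge is consumed there, which makes 22.0 % target, and that neighbour holds 20.7 % target with 38.7 % side product.

(The readings are simulated with constants of no real substance; the scatter is artificial.)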